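Readings and results stem from a simulated flask for an exercise; scatter was added.

The unit here is the charge of G, and every amount below is a fraction of it.

| setting | theta | epsilon | Thursday's | Saturday's |
|---|---|---|---|---|
| G | 34 mM | 34 mM | 34 mM | 34 mM |
| X | 4.2 mM | 23 mM | 3.40 mM | 15.0 mM |
| D | 0.52 mol% | 0.52 mol% | 0.52 mol% | 0.52 mol% |
| remark | run made earlier | run made earlier |  |  |
| time |  |  | 5.0 h | 5.0 h |

- theta (time / h: J / %): 0.500: 28.2; 1.00: 42.0; 1.50: 43.5; 2.00: 43.1; 2.50: 44.2
- epsilon (time / h: J / %): 0.200: 0; 0.667: 0.4; 1.33: 0.4; 2.00: 0; 2.50: 0.2

(scatter of a reading: 0.5 percentage points)

- the average divides the monomer in chains by the number of chains begun, living and dead together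
- the earlier runs do not show the number of chains; that part of a forecast is a guess

1. which of the two ends with the longer chains by the average number of monomer units in a chain (chains begun, living or dead) ("neither" if they lie within 10%) (Thursday's / Saturday's / neither)
2. average number of monomer units in a chain (chains begun, living or dead) at the end, Thursday's
3. average number of monomer units in a chain (chains begun, living or dead) at the end, Saturday's

In the theta run J stands flat from 1.50 h on, at 0.436 of the charge by the mean of the last 3 readings, and X was charged at 0.124. This reckoning assumes that each X removes one G. What remains then is the floor, the share of the charge that stands as G once J has stopped rising: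

floor = 1 − 0.124 − 0.436 = 0.440

Folding in the loading of D, 0.00520, gives one number, the chain number: the charge less the X share and the floor, divided by the D share. In words, it is the G that each D has to build with. It reads as a length if each D begins one chain, which is a guess, since the earlier runs do not show the number of chains.

Thursday's: (1 − 0.100 − 0.440) / 0.00520 = 88.4

Saturday's: (1 − 0.441 − 0.440) / 0.00520 = 22.8

So Thursday's flask should hold the longer chains. The epsilon run tests the number: its top line comes to −0.117, below zero, and its readings do stay at zero within the scatter. The number carries no time, and the flat theta curve allows that.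

The forecast names Thursday's, with 105 for Thursday's flask and 0 for Saturday's, which it reads as “above threshold, so no polymer”, unlike the reckoning here.

The simulation gives Thursday's, with 88.3 for Thursday's flask and 22.8 for Saturday's.

    D → L (k = 0.0428 min⁻¹)
    J + Q → G + Q, rate k2*[Q] as long as [J] is above zero (k = 7.39 min⁻¹)
    G + Q → J + Q, rate k3*[Q]*[G] (k = 493 M⁻¹ min⁻¹)
    X + G → E (k = 29.4 M⁻¹ min⁻¹)
    G + L → Q + J (k = 35.0 M⁻¹ min⁻¹)

Thursday's flask ends with G at 44.1% of the charge, the floor of 0.440 again; this is the equilibrium monomer level, 0.441 from the two steps between G and J at Q. Saturday's chains are shorter through the difference in X: with that difference taken away, Saturday's flask gives 88.3 in place of 22.8. The neighbour with 0.31 mol% of D has the same X and floor, so its chain number is 148, and the simulation stores 148.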